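The C1 ketone and the C6 lactone carbinol lie 1,6 across the ten-membered ring, and the Z C4=C5 alkene sits on the arc C1–C2–C3–C4–C5–C6. A C1–C6 bond would therefore fold the carbocycle into a cis-decalin (ring A = cyclohexene C1–C6, ring B = C1, C6, C7, C8, C9, C10), and its 1,6-glycol carries both carbonyl-level carbons.
Retrosynthetic cuts, in order: O-protecting groups; C11–C12 and C12–O6 (lactone carbonyl as CO); C6–H (enone reduction); reconnection of C1–C6; then O8–acyl, C9–O/C10–O, C4=C5, C3–C4, C8–O, C1–C2, C5–C6 and C6–O, back to (R)-carvone.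
Forward order: ring B is the carvone ring. C5 (vinyl), C2–C3 (amide enolate) and C4/C15 (isopropenyl) are attached, ring A closes by metathesis, ring B is oxygenated, glycol cleavage merges rings A and B into the ten-membered ring, and the γ-lactone closes last by carbonylation.
Stereochemistry: C7 comes from (R)-carvone and relays to the temporary centres C6 and C1 (each C–C bond forms anti to the neighbouring β substituent, which gives the cis-glycol). C8 is set by hydride from the α face, C9/C10 by hydroxyl-directed osmylation, C3 by oxazaborolidine control, and C6 is reset by Felkin–Anh reduction of the enone after the cleavage.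
Key step: step 18

Remark on numbering: germacrane numbers of the target are used throughout (carvone C1, C2, C3, C4, C5, C6 = C1, C10, C9, C8, C7, C6). β is the face of ring B that bears the C7 side chain, α is the other face.
Remark on chemistry: the carbinol carbon of the aldol adduct of step 3 and the acetal carbon of the ozonide of step 5 are expected as epimer mixtures. Both centres are erased at once, so they are left undefined in the SMILES.

Step 1
Reactants: 1 (R)-(−)-carvone
Product: 3 (5S,6S)-6-hydroxycarvone (6α-hydroxyl trans to the isopropenyl group), via lithium dienolate 2 (not isolated)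
Conditions: LiN(iPr)2, THF, −78 °C; then 2-(phenylsulfonyl)-3-phenyloxaziridine, −78 °C
Reagents that add atoms: 2-(phenylsulfonyl)-3-phenyloxaziridine, O=S(=O)(c1ccccc1)N1OC1c1ccccc1
Why: Kinetic α′-deprotonation gives the cross-conjugated dienolate, and Davis oxaziridine hydroxylation transfers oxygen to C6 on the α face, anti to the C7 isopropenyl group.

Step 2
Reactants: 3 (5S,6S)-6-hydroxycarvone
Product: 4 6α-(tert-butyldimethylsilyloxy)carvone
Conditions: TBSCl, imidazole, DMF, rt
Reagents that add atoms: tert-butyldimethylsilyl chloride, CC(C)(C)[Si](C)(C)Cl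
Why: Imidazole-promoted silylation masks the ketol O–H so that C6–H can be removed in step 3, and no stereocentre is touched.

Step 3
Reactants: 4 6α-(tert-butyldimethylsilyloxy)carvone; 5 acetaldehyde
Product: 7 6α-(1-hydroxyethyl)-6β-(tert-butyldimethylsilyloxy)carvone, via lithium enolate 6 (not isolated)
Conditions: LiN(iPr)2, THF, −78 °C; then MeCHO, −78 °C, cold quench
Reagents that add atoms: acetaldehyde (5), CC=O
Why: Aldol addition of the fully substituted lithium enolate, in which the aldehyde reaches C6 from the α face, anti to the isopropenyl group (the sense known for alkylation of 6-substituted carvones); this pushes the silyloxy group to the β face and fixes the quaternary centre.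

Step 4
Reactants: 7 6α-(1-hydroxyethyl)-6β-(tert-butyldimethylsilyloxy)carvone
Product: 8 6α-vinyl-6β-(tert-butyldimethylsilyloxy)carvone
Conditions: Martin sulfurane Ph2S[OC(CF3)2Ph]2, CH2Cl2, 0 °C to rt
Reagents that add atoms: none
Why: Martin sulfurane dehydration of a secondary alcohol; C6 carries no hydrogen, so elimination can only use the methyl group, and both carbinol epimers give the same vinyl group.

Step 5
Reactants: 8 6α-vinyl-6β-(tert-butyldimethylsilyloxy)carvone
Product: 10 7β-acetyl enone (isopropenyl group of 8 replaced by acetyl), via side-chain ozonide 9 (not isolated)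
Conditions: O3, CH2Cl2, −78 °C (Sudan Red 7B end point); then Me2S, −78 °C to rt
Reagents that add atoms: ozone, [O-][O+]=O
Why: Chemoselective ozonolysis, since the electron-rich 1,1-dialkyl alkene reacts well before the enone and before the vinyl group, which is deactivated and shielded by the silyloxy- and acyl-bearing quaternary C6; the neutral reductive work-up leaves C7 untouched.

Step 6
Reactants: 10 7β-acetyl enone
Product: 12 7β-[1-(trifluoromethylsulfonyloxy)vinyl] enone (C11 enol triflate), via terminal lithium enolate 11 (not isolated)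
Conditions: LiN(iPr)2, THF, −78 °C; then N-(5-chloro-2-pyridyl)bis(trifluoromethanesulfonimide), −78 °C
Reagents that add atoms: N-(5-chloro-2-pyridyl)bis(trifluoromethanesulfonimide), O=S(=O)(N(c1ccc(Cl)cn1)S(=O)(=O)C(F)(F)F)C(F)(F)F
Why: Kinetic deprotonation of the methyl ketone at CH3 and cold O-sulfonylation with Comins' reagent give the terminal enol triflate before equilibration to the C7 enolate can occur; the group serves as an electron-poor, non-acylating placeholder for the lactone carbonyl.

Step 7
Reactants: 12 C11 enol triflate enone; 13 N-methoxy-N-methylacetamide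
Product: 15 1β-hydroxy-1α-[2-(N-methoxy-N-methylamino)-2-oxoethyl] adduct of 12, via lithium amide enolate 14 (not isolated)
Conditions: 13, LiN(iPr)2, THF, −78 °C; then 12, −78 °C, cold quench
Reagents that add atoms: N-methoxy-N-methylacetamide (13), CC(=O)N(C)OC
Why: Kinetic 1,2-aldol addition of an amide enolate to the enone carbonyl, with axial entry from the α face anti to the axial 6β-silyloxy group (Felkin–Anh sense), so C2 ends up cis to the vinyl group and O1 cis to O6.

Step 8
Reactants: 15 1β-hydroxy Weinreb amide
Product: 16 8-oxo derivative of 15 (C8 enone)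
Conditions: Rh2(cap)4 (dirhodium tetracaprolactamate, 1 mol %), t-BuOOH (70 % in water), CH2Cl2, rt
Reagents that add atoms: tert-butyl hydroperoxide, CC(C)(C)OO
Why: Dirhodium-catalysed allylic C–H oxidation with the selectivity known from valencene-to-nootkatone oxidations: C8 is the only ring methylene allylic to the electron-rich trisubstituted alkene (C1 is quaternary), and the free tertiary allylic alcohol, which chromium reagents would transpose, is tolerated.

Step 9
Reactants: 16 C8 enone
Product: 17 8β-alcohol
Conditions: NaBH4, CeCl3·7H2O, MeOH, −78 °C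
Reagents that add atoms: none
Why: Luche 1,2-reduction in which the axial 6β-silyloxy group, 1,3 to C8, blocks the β trajectory, so hydride arrives from the α face and gives the 8β alcohol cis to the C7 side chain.

Step 10
Reactants: 17 8β-alcohol; 18 isopropenylmagnesium bromide
Product: 19 isopropenyl ketone (C3 ketone, C4=CH2, 6β-silyl ether retained)
Conditions: 18 (3.5 equiv), THF, −78 to 0 °C
Reagents that add atoms: isopropenylmagnesium bromide (18), C=C(C)[Mg]Br
Why: Weinreb ketone synthesis: after deprotonation of the two hydroxyl groups the Grignard reagent forms the stable magnesium chelate, which releases the vinyl ketone only on work-up, so no second addition takes place.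

Step 11
Reactants: 19 isopropenyl ketone
Product: 20 1β,6β,8β-triol dienone
Conditions: HF·pyridine, pyridine, THF, 0 °C to rt
Reagents that add atoms: none
Why: Buffered fluoride cleavage of the tertiary silyl ether spares the base-sensitive β-hydroxy vinyl ketone and the enol triflate, and it frees the allylic hydroxyl group that speeds up the metathesis.

Step 12
Reactants: 20 1β,6β,8β-triol dienone
Product: 21 cis-decalin enone triol (ring A 4-en-3-one)
Conditions: second-generation Hoveyda–Grubbs catalyst (5 mol %), toluene, 80 °C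
Reagents that add atoms: none
Why: Ring-closing metathesis of the cis-disposed α vinyl group and α side chain forms C4=C5 inside a six-membered ring, where only the Z geometry can exist; the enol triflate and C9=C10 alkenes could only close strained four-membered rings and stay out.

Step 13
Reactants: 21 cis-decalin enone triol; 22 tigloyl chloride
Product: 23 8β-tiglate
Conditions: 22, Et3N, DMAP (cat.), CH2Cl2, 0 °C to rt
Reagents that add atoms: tigloyl chloride (22), C/C=C(\C)C(=O)Cl
Why: DMAP-catalysed acylation reaches only O8, the sole secondary hydroxyl group, because the two ring-fusion alcohols are tertiary and inert.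

Step 14
Reactants: 23 8β-tiglate
Product: 24 9β,10β-diol
Conditions: OsO4 (5 mol %), Me3NO·2H2O, CH2Cl2, 0 °C to rt
Reagents that add atoms: osmium tetroxide (catalytic oxygen carrier), O=[Os](=O)(=O)=O; trimethylamine N-oxide, C[N+](C)(C)[O-]; water, O
Why: Hydrogen-bond-directed syn-dihydroxylation in a non-coordinating solvent: C9=C10 is the only electron-rich alkene (enone, tiglate and enol triflate are deactivated), its α face is covered by C2 of ring A, and the 1β- and 6β-hydroxyl groups guide octavalent osmium to the β face, setting C9 and C10 cis to O8.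

Step 15
Reactants: 24 9β,10β-diol
Product: 25 9,10-acetonide
Conditions: 2-methoxypropene, PPTS (cat.), CH2Cl2, 0 °C
Reagents that add atoms: 2-methoxypropene, C=C(C)OC
Why: Kinetic ketalisation starts at the only secondary hydroxyl group (O9) and closes onto the cis O10, so the far slower tertiary–tertiary 1,6-glycol stays free.

Step 16
Reactants: 25 9,10-acetonide
Product: 26 3β-alcohol (3S)
Conditions: (R)-2-methyl-CBS-oxazaborolidine (20 mol %), catecholborane, toluene, −78 °C
Reagents that add atoms: none
Why: Corey–Bakshi–Shibata 1,2-reduction of a 2-methylcyclohexenone, in which the methyl-bearing alkene side acts as the large group, so the (R)-catalyst gives the 3S alcohol; this is reinforced by the substrate, because the axial 1β-hydroxyl group hinders the β trajectory and hydride enters from the α face.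

Step 17
Reactants: 26 3β-alcohol
Product: 27 3β-triethylsilyl ether, the cis-decalin-1β,6β-diol
Conditions: TESCl, imidazole, CH2Cl2, 0 °C
Reagents that add atoms: triethylsilyl chloride, CC[Si](CC)(CC)Cl
Why: Silylation of the only secondary hydroxyl group leaves the tertiary glycol free and masks O3, which would otherwise form a furan with the Z-enone made in the next step.

Step 18
Reactants: 27 cis-decalin-1β,6β-diol
Product: 29 (4Z)-cyclodec-4-ene-1,6-dione, via cyclic plumbate 28 (not isolated)
Conditions: Pb(OAc)4, NaHCO3 (solid), CH2Cl2, −20 °C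
Reagents that add atoms: none
Why: The gauche 1β,6β-glycol displaces two acetates from tetravalent lead to give the five-membered cyclic plumbate 28, which collapses in a concerted two-electron fragmentation that breaks C1–C6, turns both carbinol carbons into carbonyl groups and releases divalent lead as Pb(OAc)2. This is the Criegee glycol cleavage, and its closest relative is the known conversion of bicyclo[4.4.0]decane-1,6-diols into cyclodecane-1,6-diones. No ring is closed: rings A and B merge into the ten-membered ring by deletion of their shared bond, so no medium-ring closure has to be paid for, and relief of the three syn-axial C–O bonds on ring B adds driving force. No stereocentre is created; C3, C7, C8, C9 and C10 are spectators, and C4=C5 keeps the Z geometry that ring A imposed. The step needs cleavage of one glycol only and a neutral medium: O9 and O10 are locked in the acetonide so that neither C9–C10 nor C1–C10 can react, O3 is silylated, and solid NaHCO3 at low temperature takes up the acetic acid without forming enolates that would start transannular aldol closure, loss of the C8 tiglate or epimerisation at C7. The C11 enol triflate, used in place of an acrylate, keeps C7–H less acidic and cannot acylate the tertiary 6-hydroxyl group before the cleavage.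

Step 19
Reactants: 29 (4Z)-cyclodec-4-ene-1,6-dione
Product: 30 6α-alcohol (6R)
Conditions: NaBH4, CeCl3·7H2O, MeOH–CH2Cl2, −78 °C, directly on the crude dione
Reagents that add atoms: none
Why: Luche 1,2-reduction in which the conjugated C6 carbonyl reacts in preference to the C1 ketone flanked by the fully substituted C10, and hydride approaches from the ring periphery anti to the C7 side chain held perpendicular to the carbonyl (Felkin–Anh), giving the 6α alcohol trans to that side chain.

Step 20
Reactants: 30 6α-alcohol
Product: 31 trans-fused α-methylene-γ-butyrolactone (3-O-TES, 9,10-acetonide)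
Conditions: Pd(PPh3)4 (10 mol %), CO (1 atm), iPr2NEt, MeCN, 50 °C
Reagents that add atoms: carbon monoxide, [C-]#[O+]
Why: Carbonylative lactonisation of a hydroxy enol triflate: oxidative addition of zerovalent palladium to the C11–O bond, CO insertion to the acyl complex of divalent palladium and 5-exo capture by the 6α-hydroxyl group build C12 and close the lactone without touching C6 or C7.

Step 21
Reactants: 31 protected lactone
Product: 32 CNP0106709.2
Conditions: CF3CO2H, H2O, THF, 0 °C to rt
Reagents that add atoms: none
Why: Aqueous acid hydrolyses the triethylsilyl ether and the isopropylidene ketal in one operation, while tiglate, lactone and β-hydroxy ketone should survive the short cold exposure, and no stereocentre is involved.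

Compound list
1 | (R)-(−)-carvone | CC1=CC[C@H](CC1=O)C(C)=C | starting material
2 | lithium cross-conjugated dienolate of 1 | CC1=CC[C@H](C=C1O[Li])C(C)=C | intermediate
3 | (5S,6S)-6-hydroxycarvone (6α-OH) | CC1=CC[C@@H](C(C)=C)[C@H](O)C1=O | intermediate
4 | 6α-(tert-butyldimethylsilyloxy)carvone | CC1=CC[C@@H](C(C)=C)[C@H](O[Si](C)(C)C(C)(C)C)C1=O | intermediate
5 | acetaldehyde | CC=O | starting material
6 | lithium enolate of 4 (C1=C6) | CC1=CC[C@@H](C(C)=C)C(O[Si](C)(C)C(C)(C)C)=C1O[Li] | intermediate
7 | 6α-(1-hydroxyethyl)-6β-(TBS-oxy)carvone (carbinol epimers) | CC1=CC[C@@H](C(C)=C)[C@](O[Si](C)(C)C(C)(C)C)(C(C)O)C1=O | intermediate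
8 | 6α-vinyl-6β-(TBS-oxy)carvone | CC1=CC[C@@H](C(C)=C)[C@](O[Si](C)(C)C(C)(C)C)(C=C)C1=O | intermediate
9 | 1,2,4-trioxolane of the isopropenyl group of 8 | CC1=CC[C@@H](C2(C)OCOO2)[C@](O[Si](C)(C)C(C)(C)C)(C=C)C1=O | intermediate
10 | 7β-acetyl-6α-vinyl-6β-(TBS-oxy) enone | CC1=CC[C@@H](C(C)=O)[C@](O[Si](C)(C)C(C)(C)C)(C=C)C1=O | intermediate
11 | terminal lithium enolate of 10 | CC1=CC[C@@H](C(=C)O[Li])[C@](O[Si](C)(C)C(C)(C)C)(C=C)C1=O | intermediate
12 | C11 enol triflate enone | CC1=CC[C@@H](C(=C)OS(=O)(=O)C(F)(F)F)[C@](O[Si](C)(C)C(C)(C)C)(C=C)C1=O | intermediate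
13 | N-methoxy-N-methylacetamide | CC(=O)N(C)OC | starting material
14 | lithium enolate of 13 | C=C(O[Li])N(C)OC | intermediate
15 | 1β-hydroxy Weinreb amide (C2 chain α, cis to vinyl) | CC1=CC[C@@H](C(=C)OS(=O)(=O)C(F)(F)F)[C@](O[Si](C)(C)C(C)(C)C)(C=C)[C@]1(O)CC(=O)N(C)OC | intermediate
16 | 8-oxo derivative of 15 | CC1=CC(=O)[C@@H](C(=C)OS(=O)(=O)C(F)(F)F)[C@](O[Si](C)(C)C(C)(C)C)(C=C)[C@]1(O)CC(=O)N(C)OC | intermediate
17 | 8β-alcohol | CC1=C[C@@H](O)[C@@H](C(=C)OS(=O)(=O)C(F)(F)F)[C@](O[Si](C)(C)C(C)(C)C)(C=C)[C@]1(O)CC(=O)N(C)OC | intermediate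
18 | isopropenylmagnesium bromide | C=C(C)[Mg]Br | starting material
19 | isopropenyl ketone (6β-OTBS) | CC1=C[C@@H](O)[C@@H](C(=C)OS(=O)(=O)C(F)(F)F)[C@](O[Si](C)(C)C(C)(C)C)(C=C)[C@]1(O)CC(=O)C(C)=C | intermediate
20 | 1β,6β,8β-triol dienone | CC1=C[C@@H](O)[C@@H](C(=C)OS(=O)(=O)C(F)(F)F)[C@](O)(C=C)[C@]1(O)CC(=O)C(C)=C | intermediate
21 | cis-decalin enone triol | CC1=C[C@@H](O)[C@@H](C(=C)OS(=O)(=O)C(F)(F)F)[C@]2(O)C=C(C)C(=O)C[C@]12O | intermediate
22 | tigloyl chloride | C/C=C(\C)C(=O)Cl | starting material
23 | 8β-tiglate | CC1=C[C@@H](OC(=O)/C(C)=C/C)[C@@H](C(=C)OS(=O)(=O)C(F)(F)F)[C@]2(O)C=C(C)C(=O)C[C@]12O | intermediate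
24 | 9β,10β-diol | C[C@]1(O)[C@@H](O)[C@@H](OC(=O)/C(C)=C/C)[C@@H](C(=C)OS(=O)(=O)C(F)(F)F)[C@]2(O)C=C(C)C(=O)C[C@]12O | intermediate
25 | 9,10-acetonide | C[C@@]13OC(C)(C)O[C@H]3[C@@H](OC(=O)/C(C)=C/C)[C@@H](C(=C)OS(=O)(=O)C(F)(F)F)[C@]2(O)C=C(C)C(=O)C[C@]12O | intermediate
26 | 3β-alcohol (3S) | C[C@@]13OC(C)(C)O[C@H]3[C@@H](OC(=O)/C(C)=C/C)[C@@H](C(=C)OS(=O)(=O)C(F)(F)F)[C@]2(O)C=C(C)[C@@H](O)C[C@]12O | intermediate
27 | cis-decalin-1β,6β-diol, 3β-OTES (cleavage precursor) | C[C@@]13OC(C)(C)O[C@H]3[C@@H](OC(=O)/C(C)=C/C)[C@@H](C(=C)OS(=O)(=O)C(F)(F)F)[C@]2(O)C=C(C)[C@@H](O[Si](CC)(CC)CC)C[C@]12O | intermediate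
28 | cyclic 1,6-plumbate diacetate | C[C@@]13OC(C)(C)O[C@H]3[C@@H](OC(=O)/C(C)=C/C)[C@@H](C(=C)OS(=O)(=O)C(F)(F)F)[C@]2(O4)C=C(C)[C@@H](O[Si](CC)(CC)CC)C[C@]12O[Pb]4(OC(C)=O)OC(C)=O | intermediate
29 | (4Z)-cyclodec-4-ene-1,6-dione | C[C@]12OC(C)(C)O[C@H]1[C@@H](OC(=O)/C(C)=C/C)[C@@H](C(=C)OS(=O)(=O)C(F)(F)F)C(=O)/C=C(/C)[C@@H](O[Si](CC)(CC)CC)CC2=O | intermediate
30 | 6α-alcohol (6R) | C[C@]12OC(C)(C)O[C@H]1[C@@H](OC(=O)/C(C)=C/C)[C@@H](C(=C)OS(=O)(=O)C(F)(F)F)[C@H](O)/C=C(/C)[C@@H](O[Si](CC)(CC)CC)CC2=O | intermediate
31 | protected trans-fused α-methylene-γ-lactone | C[C@]12OC(C)(C)O[C@H]1[C@@H](OC(=O)/C(C)=C/C)[C@H]3C(=C)C(=O)O[C@@H]3/C=C(/C)[C@@H](O[Si](CC)(CC)CC)CC2=O | intermediate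
32 | CNP0106709.2 | C=C1C(=O)O[C@@H]2/C=C(/C)[C@@H](O)CC(=O)[C@@](C)(O)[C@@H](O)[C@@H](OC(=O)/C(C)=C/C)[C@@H]12 | target

Total step count: 21. Longest linear sequence: 21 steps (1 to 32, fully linear).

Steps most likely to fail

Step 7. The C1 carbonyl lies between the quaternary C6 and the methyl-bearing C10, so the addition may be slow, may revert by retro-aldol cleavage on warming, or may drift to 1,4-addition. The fallback sets out from 12 and returns at 19. It uses a smaller, practically irreversible carbanion. Cyanomethyllithium (acetonitrile, n-butyllithium, THF, −78 °C) should add to C1 in the same α sense to give β-hydroxy nitrile F1. Rh2(cap)4/t-BuOOH oxidation gives C8 enone F2, and Luche reduction gives 8β-alcohol F3. Excess isopropenylmagnesium bromide, assisted by the neighbouring alkoxide, adds to the nitrile to give, after protonation, ketimine F4, which aqueous oxalic acid hydrolyses to 19.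

Step 14. Osmium may be delivered to the α face if hydrogen bonding does not outweigh the steric demand of the β-oriented tiglate, or it may be diverted to the ring A enone by the allylic 6-hydroxyl group. The fallback sets out from 23 and returns at 24. It uses the Woodward variant of the Prévost reaction, which places the cis-diol on the face opposite to the one the electrophile prefers. Iodine and AgOAc in acetic acid form the iodonium ion on the α face, and acetate opens it at C10 from the β face to give trans-iodo acetate F5. Silver-assisted displacement through the acetoxonium ion in wet acetic acid gives β-cis hydroxy acetate F6. K2CO3 in methanol at 0 °C removes the acetate faster than the conjugated tiglate and gives 24.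

Step 19. Facial selectivity in the flexible ten-membered ring may be poor, with hydride entering from the face that leads to the 6β-alcohol. The fallback sets out from 29 and returns at 30. It corrects the centre by inversion, which is possible here because the enol triflate cannot lactonise onto the wrong epimer. The Luche product 6β-alcohol F7 is treated with formic acid, PPh3 and diisopropyl azodicarboxylate (Mitsunobu reaction) to give 6α-formate F8, and KHCO3 in methanol cleaves the formate to 30.

Further compounds
F1 | step 7 | β-hydroxy nitrile (1β-OH, 1α-cyanomethyl) | CC1=CC[C@@H](C(=C)OS(=O)(=O)C(F)(F)F)[C@](O[Si](C)(C)C(C)(C)C)(C=C)[C@]1(O)CC#N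
F2 | step 7 | C8 enone nitrile | CC1=CC(=O)[C@@H](C(=C)OS(=O)(=O)C(F)(F)F)[C@](O[Si](C)(C)C(C)(C)C)(C=C)[C@]1(O)CC#N
F3 | step 7 | 8β-alcohol nitrile | CC1=C[C@@H](O)[C@@H](C(=C)OS(=O)(=O)C(F)(F)F)[C@](O[Si](C)(C)C(C)(C)C)(C=C)[C@]1(O)CC#N
F4 | step 7 | C3 ketimine | CC1=C[C@@H](O)[C@@H](C(=C)OS(=O)(=O)C(F)(F)F)[C@](O[Si](C)(C)C(C)(C)C)(C=C)[C@]1(O)CC(=N)C(C)=C
F5 | step 14 | 9α-iodo-10β-acetate | C[C@]1(OC(C)=O)[C@H](I)[C@@H](OC(=O)/C(C)=C/C)[C@@H](C(=C)OS(=O)(=O)C(F)(F)F)[C@]2(O)C=C(C)C(=O)C[C@]12O
F6 | step 14 | 9β-acetoxy-10β-ol | C[C@]1(O)[C@@H](OC(C)=O)[C@@H](OC(=O)/C(C)=C/C)[C@@H](C(=C)OS(=O)(=O)C(F)(F)F)[C@]2(O)C=C(C)C(=O)C[C@]12O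
F7 | step 19 | 6β-alcohol (6S) | C[C@]12OC(C)(C)O[C@H]1[C@@H](OC(=O)/C(C)=C/C)[C@@H](C(=C)OS(=O)(=O)C(F)(F)F)[C@@H](O)/C=C(/C)[C@@H](O[Si](CC)(CC)CC)CC2=O
F8 | step 19 | 6α-formate | C[C@]12OC(C)(C)O[C@H]1[C@@H](OC(=O)/C(C)=C/C)[C@@H](C(=C)OS(=O)(=O)C(F)(F)F)[C@H](OC=O)/C=C(/C)[C@@H](O[Si](CC)(CC)CC)CC2=O
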